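Compound numbers used throughout: **1** 1,2,4,5-tetramethoxybenzene; **4** 2,3,5,6-tetramethoxyphenol; **5**–**7** ring A aldehydes; **8** oxime; **10** nitrile oxide; **11**–**13** anisole, methoxyacetyl chloride, ring B ketone; **14** pyrrolidine; **15** enamine; **17** isoxazole; **18** enaminone; **20** target. Compounds **2**, **3**, **9**, **16** and **19** are intermediates that are not isolated.

## The problem

Target **20**, 7-hydroxy-3,5,6,8-tetramethoxy-2-(4-methoxyphenyl)-4H-chromen-4-one, is a flat, achiral flavone. There is no stereocentre to set, so the difficulty lies in regiochemistry and in the oxygenation pattern. Every carbon of ring A is substituted: C5, C6 and C8 carry methyl ethers, C7 a free hydroxyl and C8a the ring oxygen O1. Five contiguous oxygens must therefore be placed, and O7 and O1 kept distinct from the three methyl ethers. Ring C is oxygenated at all three carbons: C4 as the carbonyl, C3 as a methyl ether and C2 as the enol ether carbon bonded to O1 and to ring B. The C5 methyl ether, peri to the C4 carbonyl, is the one most easily lost to Lewis acids or hot mineral acid; the pyranone is opened at C2 by hydroxide and alkoxide; and the electron-rich ring A phenols are prone to oxidation. The closing steps therefore have to be reductive or only mildly acidic. The enabling feature is the C4–C3–C2 unit: with oxygen on each carbon it is a 2-methoxy-1,3-dicarbonyl array between ring A and ring B, which is what reductive opening of a 4-methoxyisoxazole with ring A on C3 and ring B on C5 delivers. Because ring A is substituted at both positions ortho to C4a, the matching benzonitrile oxide is shielded against dimerization and can be handled as an isolable dipole.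

## Retrosynthesis

**20 back to enaminone 18.** The O1–C2 bond is cut and the C4 carbonyl is traced back to an enamine carbon. Enaminone **18** would hydrolyse in dilute acid to 2-methoxy-1,3-diketone **19**, which cyclodehydrates as in the last stage of a classical flavone synthesis. Only the hydroxyl next to the side chain can reach the anisoyl carbonyl, so the free C7 hydroxyl needs no protection at this stage. The forward step must be mild enough to leave the C5 methyl ether alone.

**18 back to isoxazole 17.** The N–O bond is re-formed and both phenols are capped as benzyl ethers. One hydrogenation then does three jobs in the forward direction: N–O cleavage and two debenzylations. Isoxazole **17** is aromatic, neutral and carries all three ring C carbons at the final oxidation level. Benzyl is preferred over silyl or acetal groups because it survives nitrile oxide generation and leaves under the conditions that open the heterocycle.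

**17 back to nitrile oxide 10 and enamine 15.** Two bonds of the isoxazole are cut: the C–C bond that becomes C4–C3 of the flavone, and the bond from the ring oxygen to the carbon that becomes C2. This is the most convergent cut available, splitting the molecule into a ring A piece and a ring B piece of similar size. Against a Claisen-type acylation of a ketone enolate by a di-ortho-substituted aroyl unit, it has the advantage that the linear nitrile oxide carbon is easy to approach even between two ortho substituents. The forward reaction must be regioselective: the methoxy-bearing carbon of **15** has to bond to the dipole carbon. It must also end in loss of pyrrolidine.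

**10 back to 1,2,4,5-tetramethoxybenzene 1.** Nitrile oxide **10** comes from oxime **8** and that from aldehyde **7**. Aldehyde **7** is the dibenzyl ether of dihydroxy aldehyde **6**. In **6** the ortho hydroxyl is exposed by chelation-controlled cleavage of one of the two equivalent ortho methyl ethers of the mirror-symmetric aldehyde **5**. Symmetry is what makes this short: either ortho ether gives the same product. Aldehyde **5** arises by para-formylation of phenol **4**, whose only free ring carbon is the one wanted. Phenol **4** arises from **1** by metalation between two methoxy groups, borylation and oxidation, which supplies the fifth oxygen that **1** lacks.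

**15 back to anisole 11, methoxyacetyl chloride 12 and pyrrolidine 14.** Enamine **15** is the pyrrolidine enamine of ketone **13**, which can enolize in one direction only. Ketone **13** is the para Friedel–Crafts product of **11** and **12**, so the C3 methoxy group of the target is bought, not made.

## Roads not taken

**Alternative 1:** The C4–C4a bond is cut. An aryloxyacrylic acid A1, with the ring A phenol oxygen on the anisyl-bearing alkene carbon and the C7 oxygen masked as a mesylate, would be cyclized in P2O5/CH3SO3H to flavone mesylate A2 by acylium attack on the single free ring A carbon.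
- Merits: the acylation site is unambiguous, the C3 methyl ether is carried in, and ring C closes directly at the flavone oxidation level with no masked intermediate. In that last respect it is better than the chosen plan, which needs two steps after its key step.
- Weak points: the ring A phenol needed for A1 has five oxygens in four different states and no symmetry, so its preparation is longer than that of **7**. A1 must have the acid cis to the aryloxy group on a tetrasubstituted enol ether. A hot, strongly acidic, dehydrating medium threatens both the enol ether and the methyl ethers. The mesylate must finally be removed from A2 with a nucleophile or base, the reagents that open the pyranone.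
- Comparison: the chosen plan sets a symmetric ring A precursor, a neutral key step and a single hydrogenation that frees both phenols against the directness of this closure.

**Alternative 2:** The O1–C2 bond is cut with demethylation built in. Ynone A3, with a mirror-symmetric 4-benzyloxy-2,3,5,6-tetramethoxyphenyl ring, would be treated with ICl. An ortho methoxy oxygen attacks the activated alkyne, chloride removes the methyl group, and 3-iodoflavone A4 results.
- Merits: ring A needs no differentiation of its ortho oxygens at all, the ynone is assembled quickly, and the cyclization is mild. In ring A economy this road is better than the chosen one, which spends a separate chelation-controlled demethylation (step 3).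
- Weak points: the iodine on C3 of A4 must be turned into a methoxy group. That means a copper- or palladium-mediated C–O coupling with methoxide on a chromone that methoxide can open at C2, or a longer borylation–oxidation–methylation detour. ICl may also iodinate the electron-rich ring B.
- Comparison: the chosen plan brings the C3 oxygen in from **12** at the outset and needs no substitution on the finished heterocycle.

**Alternative 3:** The C8a–O1 bond is cut. Diketone A5, with a symmetric 2,6-dibromo ring A, would be closed with CuI (monovalent copper), 1,10-phenanthroline and Cs2CO3. The enolate oxygen on the anisoyl carbon displaces one of the two equivalent bromides and gives 5-bromoflavone A6.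
- Merits: the symmetry again removes any regiochemical question, the C3 methyl ether is in place from the start (as in the chosen plan), and the pyranone forms directly.
- Weak points: A5 requires C-acylation of an enolate by a di-ortho-bromo aroyl unit, which is hindered and prone to O-acylation. The remaining bromide of A6 sits at the most hindered position, peri to the carbonyl, and must be exchanged for methoxide on the base-sensitive flavone, with reductive debromination as a competitor. Debenzylation by hydrogenolysis can only follow once the bromide is gone.
- Comparison: this road is about as convergent as the chosen one. The chosen plan sets against it a ring A that carries all its oxygens before the rings are joined and an endgame free of metal-mediated substitution.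

Key step: step 9

Assumption: enamine **15** is formed and used as a mixture of double-bond isomers. This is of no consequence, because both stereocentres of isoxazoline **16** are destroyed on aromatization; **16** and diketone **19** are racemic.

## Route

Step 1
Reactants: 1 1,2,4,5-tetramethoxybenzene
Product: 4 2,3,5,6-tetramethoxyphenol, via aryllithium 2 (not isolated), via dimethyl arylboronate 3 (not isolated)
Conditions: n-BuLi (1.05 equiv), TMEDA, THF, 0 °C; B(OMe)3, −78 °C → rt; AcOH, 30% aq. H2O2, 0 °C → rt
Reagents that add atoms: hydrogen peroxide, OO
Why: Directed ortho-metalation removes the ring hydrogen lying between two methoxy groups, and borylation followed by oxidative boron-to-oxygen aryl migration gives the phenol; one equivalent of base leaves the second, equivalent C–H untouched.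

Step 2
Reactants: 4 2,3,5,6-tetramethoxyphenol
Product: 5 4-hydroxy-2,3,5,6-tetramethoxybenzaldehyde
Conditions: hexamethylenetetramine, CF3CO2H, 85 °C; then 2 M aq. HCl, rt
Reagents that add atoms: hexamethylenetetramine, C1N2CN3CN1CN(C2)C3; water, O
Why: Duff formylation: the only free ring carbon is para to the hydroxyl, and the small methyleneiminium electrophile should enter between the two flanking methoxy groups as it does in the para-formylation of 2,6-disubstituted phenols; internal hydride transfer and hydrolysis release the aldehyde.

Step 3
Reactants: 5 4-hydroxy-2,3,5,6-tetramethoxybenzaldehyde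
Product: 6 2,4-dihydroxy-3,5,6-trimethoxybenzaldehyde
Conditions: BCl3 (2.2 equiv), CH2Cl2, −78 → −20 °C; H2O quench
Reagents that add atoms: none
Why: Chelation-controlled ether cleavage, as in the 5-O-demethylation of polymethoxyflavones: boron bridges the carbonyl oxygen and one ortho methoxy oxygen and chloride removes that methyl group; the two ortho ethers of 5 are equivalent, so one product results, and the aryloxyboron chelate then formed shields the second ortho ether at low temperature.

Step 4
Reactants: 6 2,4-dihydroxy-3,5,6-trimethoxybenzaldehyde
Product: 7 2,4-bis(benzyloxy)-3,5,6-trimethoxybenzaldehyde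
Conditions: BnBr (2.5 equiv), K2CO3, DMF, 60 °C
Reagents that add atoms: benzyl bromide, BrCc1ccccc1
Why: Williamson etherification of both phenols; the hydrogen-bonded ortho hydroxyl needs warm DMF but is alkylated as well, and both ethers will later fall in the hydrogenation that opens the isoxazole.

Step 5
Reactants: 7 2,4-bis(benzyloxy)-3,5,6-trimethoxybenzaldehyde
Product: 8 (E)-2,4-bis(benzyloxy)-3,5,6-trimethoxybenzaldehyde oxime
Conditions: NH2OH·HCl, NaOAc, EtOH/H2O, 50 °C
Reagents that add atoms: hydroxylamine hydrochloride, NO.Cl
Why: Oxime condensation under acetate buffering; the aldehyde is hindered but not enolizable, and the E oxime with hydroxyl anti to the aryl group is expected.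

Step 6
Reactants: 8 (E)-2,4-bis(benzyloxy)-3,5,6-trimethoxybenzaldehyde oxime
Product: 10 2,4-bis(benzyloxy)-3,5,6-trimethoxybenzonitrile oxide, via hydroximoyl chloride 9 (not isolated)
Conditions: NCS, DMF, rt; then Et3N, CH2Cl2, 0 °C
Reagents that add atoms: none
Why: Chlorination of the aldoxime and 1,3-dehydrochlorination with triethylamine is the standard entry to nitrile oxides; the two ortho alkoxy groups block dimerization to the furoxan, so the dipole should be isolable like other 2,6-disubstituted benzonitrile oxides, and the fully substituted ring offers NCS no carbon to chlorinate.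

Step 7
Reactants: 11 anisole; 12 methoxyacetyl chloride
Product: 13 2-methoxy-1-(4-methoxyphenyl)ethan-1-one
Conditions: AlCl3 (2.2 equiv), CH2Cl2, 0 °C → rt; ice/aq. HCl
Reagents that add atoms: none
Why: Friedel–Crafts acylation para to the methoxy group of anisole; more than two equivalents of AlCl3 are used because the α-methoxy ketone product binds the Lewis acid.

Step 8
Reactants: 13 2-methoxy-1-(4-methoxyphenyl)ethan-1-one; 14 pyrrolidine
Product: 15 1-[2-methoxy-1-(4-methoxyphenyl)ethenyl]pyrrolidine (mixture of double-bond isomers)
Conditions: TiCl4 (0.6 equiv), excess 14, toluene, 0 °C → rt; filtration under N2, used crude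
Reagents that add atoms: none
Why: Titanium tetrachloride-mediated enamine condensation, the method of choice for aryl ketones: the Lewis acid activates the carbonyl and binds the water as TiO2; the ketone can enolize only towards the CH2OMe carbon, so a single constitutional enamine forms.

Step 9
Reactants: 10 2,4-bis(benzyloxy)-3,5,6-trimethoxybenzonitrile oxide; 15 1-[2-methoxy-1-(4-methoxyphenyl)ethenyl]pyrrolidine
Product: 17 3-[2,4-bis(benzyloxy)-3,5,6-trimethoxyphenyl]-4-methoxy-5-(4-methoxyphenyl)isoxazole, via 5-pyrrolidinylisoxazoline 16 (not isolated)
Conditions: toluene, rt → 50 °C; then TsOH·H2O (cat.), rt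
Reagents that add atoms: none
Why: This is the 1,3-dipolar cycloaddition of a nitrile oxide to an enamine followed by loss of the amine, the established route to 3,4,5-trisubstituted isoxazoles. Dipole 10 adds across the C=C bond of 15 in a concerted, asynchronous [3+2] process governed by the enamine HOMO and the nitrile oxide LUMO, so the CH(OMe) carbon bonds to the nitrile oxide carbon and the amine-bearing carbon to the nitrile oxide oxygen, giving isoxazoline 16. The five-membered ring therefore closes by cycloaddition, with the C–C and the C–O bond formed in one step. The regiochemistry the route needs is secured by the substrate: the pyrrolidine nitrogen is a far stronger donor than the methoxy oxygen on the other alkene carbon, so the alkene reacts as an enamine and not as an enol ether. The two stereocentres of 16 (C4 and C5) need no control, since acid ionizes the aminal carbon to a cation stabilized by the ring oxygen and the anisyl group and loss of the C4 proton gives aromatic 17; both double-bond isomers of 15 converge. The two ortho alkoxy groups of 10 block dimerization to the furoxan, which leaves time for addition to a trisubstituted alkene, and keeping the bath at or below 50 °C avoids isomerization of the dipole to the isocyanate. No stereocentre remains in 17.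

Step 10
Reactants: 17 3-[2,4-bis(benzyloxy)-3,5,6-trimethoxyphenyl]-4-methoxy-5-(4-methoxyphenyl)isoxazole
Product: 18 (2E)-3-amino-3-(2,4-dihydroxy-3,5,6-trimethoxyphenyl)-2-methoxy-1-(4-methoxyphenyl)prop-2-en-1-one
Conditions: H2 (1 atm), Pd/C, EtOAc/MeOH, rt; filtered under N2 and carried on crude
Reagents that add atoms: none
Why: Catalytic hydrogenolysis over zerovalent palladium cleaves the weak isoxazole N–O bond and both benzyl ethers in one operation, a combination known for benzyl-protected isoxazoles; the product is a vinylogous amide held in the E form by an N–H···O=C hydrogen bond and should resist further reduction.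

Step 11
Reactants: 18 (2E)-3-amino-3-(2,4-dihydroxy-3,5,6-trimethoxyphenyl)-2-methoxy-1-(4-methoxyphenyl)prop-2-en-1-one
Product: 20 7-hydroxy-3,5,6,8-tetramethoxy-2-(4-methoxyphenyl)-4H-chromen-4-one, via 2-methoxy-1,3-diketone 19 (not isolated)
Conditions: 2 M aq. HCl, EtOH, 70 °C
Reagents that add atoms: water, O
Why: Acid hydrolysis of the enaminone gives the 1,3-diketone, whose anisoyl carbonyl is attacked by the ortho phenol (6-exo-trig) and dehydrated to the pyranone, the classical cyclodehydration of o-hydroxyaryl 1,3-diketones to flavones; only the hydroxyl next to the chain can reach, and dilute acid at moderate temperature should spare the C5 methyl ether (closure before hydrolysis, through the 4-iminium, leads to the same product).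

## Compound list

1 | 1,2,4,5-tetramethoxybenzene | COc1cc(OC)c(OC)cc1OC | starting material
2 | (2,3,5,6-tetramethoxyphenyl)lithium | [Li]c1c(OC)c(OC)cc(OC)c1OC | intermediate
3 | dimethyl (2,3,5,6-tetramethoxyphenyl)boronate | COB(OC)c1c(OC)c(OC)cc(OC)c1OC | intermediate
4 | 2,3,5,6-tetramethoxyphenol | Oc1c(OC)c(OC)cc(OC)c1OC | intermediate
5 | 4-hydroxy-2,3,5,6-tetramethoxybenzaldehyde | O=Cc1c(OC)c(OC)c(O)c(OC)c1OC | intermediate
6 | 2,4-dihydroxy-3,5,6-trimethoxybenzaldehyde | O=Cc1c(O)c(OC)c(O)c(OC)c1OC | intermediate
7 | 2,4-bis(benzyloxy)-3,5,6-trimethoxybenzaldehyde | O=Cc1c(OCc2ccccc2)c(OC)c(OCc2ccccc2)c(OC)c1OC | intermediate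
8 | (E)-2,4-bis(benzyloxy)-3,5,6-trimethoxybenzaldehyde oxime | O/N=C/c1c(OCc2ccccc2)c(OC)c(OCc2ccccc2)c(OC)c1OC | intermediate
9 | (Z)-2,4-bis(benzyloxy)-N-hydroxy-3,5,6-trimethoxybenzenecarboximidoyl chloride | O/N=C(\Cl)c1c(OCc2ccccc2)c(OC)c(OCc2ccccc2)c(OC)c1OC | intermediate
10 | 2,4-bis(benzyloxy)-3,5,6-trimethoxybenzonitrile oxide | [O-][N+]#Cc1c(OCc2ccccc2)c(OC)c(OCc2ccccc2)c(OC)c1OC | intermediate
11 | anisole | COc1ccccc1 | starting material
12 | methoxyacetyl chloride | COCC(=O)Cl | starting material
13 | 2-methoxy-1-(4-methoxyphenyl)ethan-1-one | COCC(=O)c1ccc(OC)cc1 | intermediate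
14 | pyrrolidine | C1CCNC1 | starting material
15 | 1-[2-methoxy-1-(4-methoxyphenyl)ethenyl]pyrrolidine (mixture of double-bond isomers) | COC=C(N1CCCC1)c1ccc(OC)cc1 | intermediate
16 | 3-[2,4-bis(benzyloxy)-3,5,6-trimethoxyphenyl]-4-methoxy-5-(4-methoxyphenyl)-5-(pyrrolidin-1-yl)-4,5-dihydroisoxazole (racemic, mixture of diastereomers) | COC1C(c2c(OCc3ccccc3)c(OC)c(OCc3ccccc3)c(OC)c2OC)=NOC1(N4CCCC4)c5ccc(OC)cc5 | intermediate
17 | 3-[2,4-bis(benzyloxy)-3,5,6-trimethoxyphenyl]-4-methoxy-5-(4-methoxyphenyl)isoxazole | COc1ccc(-c2onc(-c3c(OCc4ccccc4)c(OC)c(OCc4ccccc4)c(OC)c3OC)c2OC)cc1 | intermediate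
18 | (2E)-3-amino-3-(2,4-dihydroxy-3,5,6-trimethoxyphenyl)-2-methoxy-1-(4-methoxyphenyl)prop-2-en-1-one | N/C(=C(/OC)C(=O)c1ccc(OC)cc1)c1c(O)c(OC)c(O)c(OC)c1OC | intermediate
19 | 1-(2,4-dihydroxy-3,5,6-trimethoxyphenyl)-2-methoxy-3-(4-methoxyphenyl)propane-1,3-dione (racemic, enolizable) | COc1ccc(cc1)C(=O)C(OC)C(=O)c1c(O)c(OC)c(O)c(OC)c1OC | intermediate
20 | 7-hydroxy-3,5,6,8-tetramethoxy-2-(4-methoxyphenyl)-4H-chromen-4-one | COc1ccc(-c2oc3c(OC)c(O)c(OC)c(OC)c3c(=O)c2OC)cc1 | target

## Step count and least certain steps

Total step count: 11. Longest linear sequence: 9 steps (steps 1–6, 9, 10 and 11, from 1,2,4,5-tetramethoxybenzene); steps 7 and 8 form the ring B branch.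

**Step 9 (key step).** The cycloaddition may be slow, because a di-ortho-substituted dipole meets a trisubstituted, moisture-sensitive alkene. During a long reaction the enamine could hydrolyse back to the ketone, or the dipole could isomerize to the isocyanate. Fallback: the route is re-entered from ketone **13** and nitrile oxide **10** without an enamine. The lithium enolate of **13** (LDA, THF, −78 °C) adds to **10** through carbon and closes through oxygen, the known enolate–nitrile oxide condensation. This gives 3-[2,4-bis(benzyloxy)-3,5,6-trimethoxyphenyl]-4-methoxy-5-(4-methoxyphenyl)-4,5-dihydro-1,2-oxazol-5-ol F1, which is dehydrated with TsOH in warm toluene to isoxazole **17**.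

**Step 2.** Formylation at a carbon flanked by two buttressed methoxy groups may stall, or the electron-rich phenol may be oxidized in hot acid. Fallback: from phenol **4**, the hydroxyl is protected as 1,2,4,5-tetramethoxy-3-(methoxymethoxy)benzene F2 (MOMCl, i-Pr2NEt). The remaining ring hydrogen, again between two methoxy groups, is lithiated with n-BuLi and quenched with DMF to give 4-(methoxymethoxy)-2,3,5,6-tetramethoxybenzaldehyde F3. Methanolic HCl at room temperature removes the acetal and returns the route to **5**.

**Step 3.** Selectivity may be lost. With a free phenol next to crowded methyl ethers, the Lewis acid could also cleave an ether adjacent to the C4 oxygen or the second ortho ether. Fallback: from **5**, the para hydroxyl is benzylated first (BnBr, K2CO3) to 4-(benzyloxy)-2,3,5,6-tetramethoxybenzaldehyde F4. The milder, strictly chelation-dependent MgI2·OEt2 then removes one ortho methyl group to give 4-(benzyloxy)-2-hydroxy-3,5,6-trimethoxybenzaldehyde F5. A second benzylation brings the route back at **7**.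

**Step 10.** The two hydrogenolyses may not keep pace: slow N–O cleavage of a hindered triaryl-type isoxazole, or on forcing, over-reduction of the enaminone. Fallback: from **17**, the N–O bond is cleaved by Mo(CO)6 (zerovalent molybdenum) in wet acetonitrile at 80 °C to give (2E)-3-amino-3-[2,4-bis(benzyloxy)-3,5,6-trimethoxyphenyl]-2-methoxy-1-(4-methoxyphenyl)prop-2-en-1-one F6. Its benzyl ethers are then removed in a short, separate hydrogenolysis over Pd/C, returning the route at **18**.

## Further compounds

F1 | step 9 | 3-[2,4-bis(benzyloxy)-3,5,6-trimethoxyphenyl]-4-methoxy-5-(4-methoxyphenyl)-4,5-dihydro-1,2-oxazol-5-ol (racemic, mixture of diastereomers) | COC1C(c2c(OCc3ccccc3)c(OC)c(OCc3ccccc3)c(OC)c2OC)=NOC1(O)c4ccc(OC)cc4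
F2 | step 2 | 1,2,4,5-tetramethoxy-3-(methoxymethoxy)benzene | COCOc1c(OC)c(OC)cc(OC)c1OC
F3 | step 2 | 4-(methoxymethoxy)-2,3,5,6-tetramethoxybenzaldehyde | COCOc1c(OC)c(OC)c(C=O)c(OC)c1OC
F4 | step 3 | 4-(benzyloxy)-2,3,5,6-tetramethoxybenzaldehyde | O=Cc1c(OC)c(OC)c(OCc2ccccc2)c(OC)c1OC
F5 | step 3 | 4-(benzyloxy)-2-hydroxy-3,5,6-trimethoxybenzaldehyde | O=Cc1c(O)c(OC)c(OCc2ccccc2)c(OC)c1OC
F6 | step 10 | (2E)-3-amino-3-[2,4-bis(benzyloxy)-3,5,6-trimethoxyphenyl]-2-methoxy-1-(4-methoxyphenyl)prop-2-en-1-one | N/C(=C(/OC)C(=O)c1ccc(OC)cc1)c1c(OCc2ccccc2)c(OC)c(OCc2ccccc2)c(OC)c1OC
A1 | alternative 1 | (2E)-3-{3-[(methanesulfonyl)oxy]-2,4,5-trimethoxyphenoxy}-2-methoxy-3-(4-methoxyphenyl)prop-2-enoic acid | COc1ccc(cc1)/C(Oc1cc(OC)c(OC)c(OS(C)(=O)=O)c1OC)=C(\OC)C(=O)O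
A2 | alternative 1 | 3,5,6,8-tetramethoxy-2-(4-methoxyphenyl)-4-oxo-4H-chromen-7-yl methanesulfonate | COc1ccc(-c2oc3c(OC)c(OS(C)(=O)=O)c(OC)c(OC)c3c(=O)c2OC)cc1
A3 | alternative 2 | 1-[4-(benzyloxy)-2,3,5,6-tetramethoxyphenyl]-3-(4-methoxyphenyl)prop-2-yn-1-one | COc1ccc(cc1)C#CC(=O)c1c(OC)c(OC)c(OCc2ccccc2)c(OC)c1OC
A4 | alternative 2 | 7-(benzyloxy)-3-iodo-5,6,8-trimethoxy-2-(4-methoxyphenyl)-4H-chromen-4-one | COc1ccc(-c2oc3c(OC)c(OCc4ccccc4)c(OC)c(OC)c3c(=O)c2I)cc1
A5 | alternative 3 | 1-[4-(benzyloxy)-2,6-dibromo-3,5-dimethoxyphenyl]-2-methoxy-3-(4-methoxyphenyl)propane-1,3-dione | COc1ccc(cc1)C(=O)C(OC)C(=O)c1c(Br)c(OC)c(OCc2ccccc2)c(OC)c1Br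
A6 | alternative 3 | 7-(benzyloxy)-5-bromo-3,6,8-trimethoxy-2-(4-methoxyphenyl)-4H-chromen-4-one | COc1ccc(-c2oc3c(OC)c(OCc4ccccc4)c(OC)c(Br)c3c(=O)c2OC)cc1
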